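**Retrosynthetic overview**
- The target is a tri-ortho-substituted diaryl ether made of two preformed olivetolate (β-resorcylate) rings, so no ring is built; only the Ar–O–Ar bond joins the halves.
- Last step: hydrogenolysis of three benzyl groups (ring-A 4-OBn, ring-B 2-OBn and CO2Bn) frees both phenols and the acid and leaves the ring-A methyl ester.
- Key disconnection: the C–O bond between the ring-A 2-oxygen and the ring-B carbon flanked by OMe and pentyl, made by a one-flask C–H iodination / λ3-iodane / aryl(trimethoxyphenyl)iodonium aryl transfer to the ring-A phenoxide.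
- Ring-A phenol: methyl olivetolate, 4-O-benzylated. Ring-B arene: olivetolic acid, benzyl-esterified, then 4-O-methylated and 2-O-benzylated.

Assumption: the target has no stereocentre or isolable stereoaxis, so "single enantiomer" means the one achiral constitution drawn; methyl olivetolate and olivetolic acid are taken as commercial building blocks.

**Step 1**
Reactants: 1 methyl olivetolate (methyl 2,4-dihydroxy-6-pentylbenzoate)
Product: 2 methyl 4-(benzyloxy)-2-hydroxy-6-pentylbenzoate
Conditions: BnBr (1.05 equiv), K2CO3, acetone, reflux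
Reagents that add atoms: benzyl bromide, BrCc1ccccc1
Why: Williamson etherification; the 2-OH is held in a hydrogen bond to the ester, so only the more acidic, unhindered 4-OH is alkylated.

**Step 2**
Reactants: 3 olivetolic acid (2,4-dihydroxy-6-pentylbenzoic acid)
Product: 4 benzyl 2,4-dihydroxy-6-pentylbenzoate
Conditions: BnBr (1.05 equiv), KHCO3, DMF, rt
Reagents that add atoms: benzyl bromide, BrCc1ccccc1
Why: Carboxylate SN2 O-alkylation; bicarbonate deprotonates only the CO2H, so both phenols stay free, and room temperature avoids decarboxylation of the β-resorcylic acid.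

**Step 3**
Reactants: 4 benzyl 2,4-dihydroxy-6-pentylbenzoate
Product: 6 benzyl 2-(benzyloxy)-4-methoxy-6-pentylbenzoate, via 4-O-methyl ether 5 (not isolated)
Conditions: MeI (1.0 equiv), K2CO3, DMF, rt; N2 purge; then BnBr (1.5 equiv), 70 °C
Reagents that add atoms: iodomethane, CI; benzyl bromide, BrCc1ccccc1
Why: Two Williamson etherifications separated by temperature; the free 4-OH is methylated at rt, and the hydrogen-bonded 2-OH reacts only on heating with benzyl bromide.

**Step 4**
Reactants: 6 benzyl 2-(benzyloxy)-4-methoxy-6-pentylbenzoate; 2 methyl 4-(benzyloxy)-2-hydroxy-6-pentylbenzoate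
Product: 10 methyl 4-(benzyloxy)-2-{4-(benzyloxy)-3-[(benzyloxy)carbonyl]-6-methoxy-2-pentylphenoxy}-6-pentylbenzoate, via aryl iodide 7 (not isolated), via hydroxy(tosyloxy)iodane 8 (not isolated), via iodonium tosylate 9 (not isolated)
Conditions: NIS (1.0 equiv), TsOH·H2O (1.1 equiv), MeCN, rt; mCPBA (1.1 equiv), 55 °C; 1,3,5-trimethoxybenzene (1.05 equiv), rt; then 2 (1.2 equiv), Cs2CO3 (4 equiv), MeCN–PhMe, 60 °C, one flask
Reagents that add atoms: none
Why: Proposed new method: a one-flask, formally dehydrogenative C–H/O–H cross-etherification in which (i) acid-promoted SEAr iodination goes to C-5 of 6 (para to OBn, ortho to OMe, the site halogen electrophiles take in 2,4-dialkoxy-6-alkylbenzoyl arenes), (ii) mCPBA/TsOH oxidises aryl iodide 7 to the Koser-type iodane 8, (iii) 1,3,5-trimethoxybenzene attacks 8 in a second SEAr to give iodonium salt 9, in which neither aryl has an ortho hydrogen so no aryne pathway is open, and (iv) the caesium phenoxide of 2 exchanges onto iodine and 3-centre-4-electron ligand coupling delivers oxygen to the ipso carbon of the less electron-rich, ester-bearing ring-B aryl while the trimethoxyphenyl group leaves as its iodide; the closest known reaction types are the one-pot preparation of aryl(trimethoxyphenyl)iodonium salts from aryl iodides and the transition-metal-free O-arylation of phenols with diaryliodonium salts, which have not been run as a single C–H aryloxylation nor used to join a doubly ortho-flanked resorcylate carbon to a chelated salicylate OH.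

**Step 5**
Reactants: 10 methyl 4-(benzyloxy)-2-{4-(benzyloxy)-3-[(benzyloxy)carbonyl]-6-methoxy-2-pentylphenoxy}-6-pentylbenzoate
Product: 11 epiphorellic acid 1 (6-hydroxy-3-[5-hydroxy-2-(methoxycarbonyl)-3-pentylphenoxy]-4-methoxy-2-pentylbenzoic acid)
Conditions: H2 (1 atm), 10% Pd/C, EtOAc, rt
Reagents that add atoms: none
Why: Heterogeneous hydrogenolysis cleaves the benzyl ester and both benzyl aryl ethers; the diaryl ether, methyl ester and methyl ether are inert, and neutral room-temperature conditions avoid decarboxylation of the salicylic acid.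

**Compound list**
1 | methyl olivetolate (methyl 2,4-dihydroxy-6-pentylbenzoate) | CCCCCc1cc(O)cc(O)c1C(=O)OC | starting material
2 | methyl 4-(benzyloxy)-2-hydroxy-6-pentylbenzoate | CCCCCc1cc(OCc2ccccc2)cc(O)c1C(=O)OC | intermediate
3 | olivetolic acid (2,4-dihydroxy-6-pentylbenzoic acid) | CCCCCc1cc(O)cc(O)c1C(=O)O | starting material
4 | benzyl 2,4-dihydroxy-6-pentylbenzoate | CCCCCc1cc(O)cc(O)c1C(=O)OCc1ccccc1 | intermediate
5 | benzyl 2-hydroxy-4-methoxy-6-pentylbenzoate | CCCCCc1cc(OC)cc(O)c1C(=O)OCc1ccccc1 | intermediate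
6 | benzyl 2-(benzyloxy)-4-methoxy-6-pentylbenzoate | CCCCCc1cc(OC)cc(OCc2ccccc2)c1C(=O)OCc1ccccc1 | intermediate
7 | benzyl 6-(benzyloxy)-3-iodo-4-methoxy-2-pentylbenzoate | CCCCCc1c(I)c(OC)cc(OCc2ccccc2)c1C(=O)OCc1ccccc1 | intermediate
8 | benzyl 6-(benzyloxy)-3-[hydroxy(tosyloxy)-λ3-iodanyl]-4-methoxy-2-pentylbenzoate | CCCCCc1c(I(O)OS(=O)(=O)c2ccc(C)cc2)c(OC)cc(OCc2ccccc2)c1C(=O)OCc1ccccc1 | intermediate
9 | {4-(benzyloxy)-3-[(benzyloxy)carbonyl]-6-methoxy-2-pentylphenyl}(2,4,6-trimethoxyphenyl)iodonium 4-methylbenzenesulfonate | CCCCCc1c([I+]c2c(OC)cc(OC)cc2OC)c(OC)cc(OCc2ccccc2)c1C(=O)OCc1ccccc1.Cc1ccc(cc1)S(=O)(=O)[O-] | intermediate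
10 | methyl 4-(benzyloxy)-2-{4-(benzyloxy)-3-[(benzyloxy)carbonyl]-6-methoxy-2-pentylphenoxy}-6-pentylbenzoate | CCCCCc1cc(OCc2ccccc2)cc(Oc2c(OC)cc(OCc3ccccc3)c(C(=O)OCc3ccccc3)c2CCCCC)c1C(=O)OC | intermediate
11 | epiphorellic acid 1 (6-hydroxy-3-[5-hydroxy-2-(methoxycarbonyl)-3-pentylphenoxy]-4-methoxy-2-pentylbenzoic acid; achiral) | CCCCCc1cc(O)cc(Oc2c(OC)cc(O)c(C(=O)O)c2CCCCC)c1C(=O)OC | target

**Totals**
Total step count: 5. Longest linear sequence: 4 steps (3 → 4 → 6 → 10 → 11); step 1 is the second branch.

**Steps most likely to fail**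

Step 4 (the proposed new step) is the main risk. Iodination could partly go to C-3 of 6, the trimethoxyphenyl group could compete in the aryl transfer, and the chelated, ortho-ester phenoxide of 2 is a weak nucleophile. The fallback uses known chemistry with the polarity reversed; it sets out from 6 and 2 and comes back at 10. Iodinate 6 (NIS, cat. TFA, MeCN) and isolate aryl iodide 7. Pd-catalysed hydroxylation (Pd2(dba)3, tBuXPhos, KOH, dioxane–H2O, 80 °C) gives benzyl 6-(benzyloxy)-3-hydroxy-4-methoxy-2-pentylbenzoate F1. Separately, triflation of 2 (Tf2O, pyridine, CH2Cl2, 0 °C) gives methyl 4-(benzyloxy)-2-pentyl-6-{[(trifluoromethyl)sulfonyl]oxy}benzoate F2. Pd-catalysed diaryl ether coupling of F1 with F2 (Pd(OAc)2, tBuXPhos, K3PO4, PhMe, 100 °C) gives 10. The electron-rich hindered ring is now the nucleophile and the ortho-ester ring the electrophile.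

Step 3 is the second risk. Residual iodomethane could methylate the 2-OH on heating, or the chelated 2-OH could benzylate slowly, giving Me/Bn crossover mixtures. The fallback sets out from 1 and comes back at 6. Methylate 1 (MeI, K2CO3, acetone, rt) to methyl 2-hydroxy-4-methoxy-6-pentylbenzoate F3 and purify it. Saponify (KOH, DMSO–H2O, 80 °C, cold acidification) to 2-hydroxy-4-methoxy-6-pentylbenzoic acid F4. Exhaustive benzylation of acid and phenol (BnBr 2.5 equiv, K2CO3, DMF, 70 °C) then gives 6 with no selectivity required.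

Step 5 is the third risk. Traces of aryl iodide could poison the catalyst, the hindered benzyl ester could cleave slowly, and the product acid decarboxylates if warmed. The fallback sets out from 10 and comes back at 11. Lewis-acid debenzylation (BCl3, pentamethylbenzene, CH2Cl2, −78 → 0 °C) removes all three benzyl groups as benzyl cations trapped by the scavenger. The methyl ether is not ortho to a carbonyl and the methyl ester is stable at this temperature; no new compound is made (F0).

**Further compounds**
F1 | step 4 | benzyl 6-(benzyloxy)-3-hydroxy-4-methoxy-2-pentylbenzoate | CCCCCc1c(O)c(OC)cc(OCc2ccccc2)c1C(=O)OCc1ccccc1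
F2 | step 4 | methyl 4-(benzyloxy)-2-pentyl-6-{[(trifluoromethyl)sulfonyl]oxy}benzoate | CCCCCc1cc(OCc2ccccc2)cc(OS(=O)(=O)C(F)(F)F)c1C(=O)OC
F3 | step 3 | methyl 2-hydroxy-4-methoxy-6-pentylbenzoate | CCCCCc1cc(OC)cc(O)c1C(=O)OC
F4 | step 3 | 2-hydroxy-4-methoxy-6-pentylbenzoic acid | CCCCCc1cc(OC)cc(O)c1C(=O)O
F0 | step 5 | none | none
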